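The readings were generated by integration for an exercise.

Eta and zeta are two recipes for the same substrate, and you have to say which gives more.

| flask | substrate | reagent in the second phase | protic impurity | remark | time | volume of the second phase over the first |
|---|---|---|---|---|---|---|
| maple | 5 mM | 1.5 equiv | 0.61 mM | run made earlier |  |  |
| birch | 5 mM | 1.5 equiv | 1.2 mM | run made earlier |  |  |
| larch | 5 mM | 1.5 equiv | 1.4 mM | run made earlier |  |  |
| ash | 5 mM | 1.3 equiv | 1.5 mM | run made earlier |  |  |
| eta | 5.0 mM | 0.750 equiv | 0.800 mM |  | 8.0 min | 0.25 |
| zeta | 5.0 mM | 1.50 equiv | 1.50 mM |  | 2.5 min | 0.25 |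

| run | time / s | product / % |
|---|---|---|
| maple | 10.0 | 51 |
| maple | 20.0 | 66 |
| maple | 40.0 | 76 |
| maple | 50.0 | 79 |
| maple | 80.0 | 84 |
| birch | 10.0 | 47 |
| birch | 20.0 | 61 |
| birch | 40.0 | 72 |
| birch | 50.0 | 78 |
| birch | 80.0 | 81 |
| larch | 10.0 | 44 |
| larch | 12.0 | 51 |
| larch | 20.0 | 59 |
| larch | 40.0 | 73 |
| larch | 80.0 | 79 |
| ash | 15.0 | 49 |
| ash | 30.0 | 63 |
| ash | 50.0 | 67 |
| ash | 60.0 | 69 |
| ash | 80.0 | 71 |

(scatter of a reading: 1.5 percentage points)

- the winner by amount of product, in percent of the substrate charged; "neither" if no more than 2 percentage points parts them (eta / zeta / neither)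
- how much product is there at the end, in percent of the substrate charged: eta
- how much product is there at the end, in percent of the substrate charged: zeta

- in the second phase: reagent in the second phase; everything else is in the first
- charges count per volume of the first phase; a concentration in a rate is the amount of a species over the volume of its own phase; every rate counts per litre of the first phase
- the earlier runs hold the two phases in the same ratio of volumes as the flask asked about
- a reading or a percentage of product counts all its forms, free or not

Start from the large thing, the reagent charged, and take off the small thing, the protic impurity, one for one. Eta keeps reagent for 0.590 of the substrate charged. Call this the usable reagent fraction: equivalents of reagent minus equivalents of impurity. Zeta keeps 1.20, maple 1.38 and ash 1.00.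

If each usable reagent makes one product, eta's ceiling is 59.0 %. Now divide the last readings by the fraction. Maple gives 0.610 and ash gives more, 0.710. From maple to ash the yield per usable reagent rises as the fraction falls, and eta's fraction is smaller than ash's. So I take ash's figure, a reading with its scatter, for eta's floor: 41.9 %.

Zeta's fraction is larger than ash's, so take ash's 71 % as zeta's floor, which is above eta's ceiling. So I expect zeta to win. Extending the line through maple and ash, my own figures are 48.3 % for eta and 78.8 % for zeta.

The forecast says zeta, with 52 % for eta and 81 % for zeta: “Reagent runs out before the substrate does”. Its eta lies inside my bracket, above my figure, and its zeta is above mine.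

The flask gives zeta: eta 51.5 %, zeta 83.1 %. The forecast stands.

    2 reagent in the reaction phase → homo dimer (k = 7.20 M⁻¹ s⁻¹)
    substrate + reagent in the reaction phase → product (k = 22.0 M⁻¹ s⁻¹)
    reagent in the reaction phase + protic impurity → quenched reagent (k = 69.0 M⁻¹ s⁻¹)
    reagent in the reaction phase ⇌ reagent in the second phase, rate k4*([reagent in the reaction phase] - [reagent in the second phase]/K4) per volume of the first phase (partition coefficient = 1.60, kL = 0.330 s⁻¹)
    crystals ⇌ product, rate k5*(cs5 - [product]) while solid is left; crystals form when [product] > cs5 (solubility = 2.10 mM, k = 18.0 s⁻¹)

In eta at 0.0171 min, substrate uses reagent 2.1 times as fast as the quench does, while substrate was charged at 6.25 times the impurity. By 8.00 min eta has 10 % of its impurity left and 48 % of its substrate, against 0 % of its reagent in the second phase and 1.84 × 10⁻⁹ mM of reagent in the reaction phase: in eta, reagent is the limiting reagent.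

Take eta with 8.5 mM of substrate, where impurity stands at 0.0941 equiv. Its fraction is 0.656, and eta's yield per usable reagent makes that 57.3 %. The computed flask gives 56.3 %.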